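## Retrosynthetic overview

- Target 15 is methyl shikimate with the same (E)-3-methylpent-2-enoyl ester on O3 and O5. Both esters are cut last: O5 while O3/O4 are tied up as an acetonide, O3 by kinetic acylation of the freed 3,4-diol.
- The C1=C2 enoate is traced to enol triflate 8 and from there to the cyclic β-keto ester 7 (oxygen on C2).
- Feature used: in the cyclohexene ring, C1 bears the ester and lies between the vinylic CH (C2) and the CH2 (C6), while C3, C4 and C5 carry the three oxygens. C1 is therefore removed as the carbon of methyl diazoacetate (C1–C2 and C1–C6 cut), leaving cyclopentanone 3 with C2–C6 and all three stereocentres.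
- Ketone 3 comes from enone 1 (C5 stereocentre bought) by dihydroxylation anti to the silyl ether and acetonide formation.
- Ring order: the carbocycle is bought five-membered and becomes the six-membered ring of the target in step 4; the dioxolane is a temporary ring (closed in step 2, opened in step 10).

Key step: step 4

Remark: ring atoms are numbered as in shikimic acid throughout (C1 carries CO2Me, C2 is the vinylic CH, C3–C5 carry oxygen with O3/O4 cis and O5 trans, C6 is CH2). The β-keto ester from the key step is assumed to sit mainly as its hydrogen-bonded enol 7 and is drawn so. Methyl diazoacetate is handled only as a dilute solution.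

## Route

Step 1
Reactants: 1 (R)-4-(tert-butyldimethylsilyloxy)cyclopent-2-en-1-one
Product: 2 (2S,3R,4R)-4-(tert-butyldimethylsilyloxy)-2,3-dihydroxycyclopentan-1-one
Conditions: OsO4 (2 mol%), NMO (1.3 equiv), acetone/H2O (8:1), 0 °C; aq. Na2SO3; crude diol taken on directly
Reagents that add atoms: osmium tetroxide O=[Os](=O)(=O)=O (delivers both oxygens); N-methylmorpholine N-oxide C[N+]1([O-])CCOCC1 (reoxidant); water O
Why: Upjohn dihydroxylation (suprafacial addition of OsO4 to the enone C=C), in which the reagent should approach the face opposite the bulky allylic silyloxy group at C4, so that the two new hydroxyls at C2 and C3 are cis to each other and trans to the silyl ether.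

Step 2
Reactants: 2 (2S,3R,4R)-4-(tert-butyldimethylsilyloxy)-2,3-dihydroxycyclopentan-1-one
Product: 3 (2S,3R,4R)-4-(tert-butyldimethylsilyloxy)-2,3-(isopropylidenedioxy)cyclopentan-1-one (cis-fused acetonide, silyl ether on the opposite face)
Conditions: 2,2-dimethoxypropane, PPTS (cat.), acetone, rt
Reagents that add atoms: 2,2-dimethoxypropane COC(C)(C)OC
Why: Acid-catalysed transacetalisation in which only the cis-1,2-diol can close the dioxolane, no stereocentre is touched, and the mild pyridinium acid should leave the silyl ether in place and not promote β-elimination.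

Step 3
Reactants: 4 glycine methyl ester hydrochloride
Product: 5 methyl diazoacetate
Conditions: NaNO2, H2SO4 (cat.), CH2Cl2/H2O, −5 °C; dried CH2Cl2 solution used without concentration
Reagents that add atoms: sodium nitrite NaNO2 [Na+].[O-]N=O
Why: Diazotisation of a primary α-amino ester, in which the diazonium ion loses its acidic α-proton instead of nitrogen and gives the acceptor-stabilised diazo compound, which is extracted into the organic layer as it forms.

Step 4
Reactants: 3 (2S,3R,4R)-4-(tert-butyldimethylsilyloxy)-2,3-(isopropylidenedioxy)cyclopentan-1-one; 5 methyl diazoacetate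
Product: 7 methyl 5-O-(tert-butyldimethylsilyl)-2-hydroxy-3,4-O-isopropylideneshikimate (enol form of the β-keto ester), via 2-oxo keto ester tautomer 6 (not isolated)
Conditions: 5 (2.0 equiv, slow addition), BF3·OEt2 (1.5 equiv), CH2Cl2, −78 → −20 °C; aq. NaHCO3
Reagents that add atoms: methyl diazoacetate (5) COC(=O)C=[N+]=[N-]
Why: BF3 activates the ketone oxygen of 3, the nucleophilic diazo carbon of 5 adds to the carbonyl carbon (new C1–C2 bond), and loss of N2 from the resulting diazonium adduct is coupled to a 1,2-shift of the ring CH2 (C6) from the former carbonyl carbon to the diazo carbon (new C1–C6 bond), giving keto ester 6 and, by tautomerisation, the chelated enol 7. The closest known reaction type is the Lewis-acid-promoted homologation of cyclic ketones with diazoacetates (Büchner–Curtius–Schlotterbeck or Tiffeneau–Demjanov-type ring expansion), which is established for cycloalkanones including α-heteroatom-substituted ones. The six-membered ring is thus closed not by a cyclisation but by one-carbon expansion of the cyclopentanone through a 1,2-alkyl shift. No lasting stereocentre is made: the carbinol centre of the adduct disappears in the shift, C1 ends as an enol carbon, and C3 next to the ketone is held by the cis-fused dioxolane, whose trans-fused epimer would be strained. The step needs the CH2 to migrate in preference to the oxygen-bearing carbon C3, and the inductively withdrawing acetal oxygen together with the greater substitution at C3 should make that carbon the poorer migrating group. The β-keto ester, bound to boron as its enolate, is far less electrophilic than 3, which should prevent a second insertion, and the low temperature is chosen to spare the acetonide and the silyl ether.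

Step 5
Reactants: 7 methyl 5-O-(tert-butyldimethylsilyl)-2-hydroxy-3,4-O-isopropylideneshikimate
Product: 8 methyl 5-O-(tert-butyldimethylsilyl)-3,4-O-isopropylidene-2-(trifluoromethanesulfonyloxy)shikimate
Conditions: Tf2O (1.2 equiv), iPr2NEt (2.0 equiv), CH2Cl2, −78 °C
Reagents that add atoms: trifluoromethanesulfonic anhydride O=S(=O)(OS(=O)(=O)C(F)(F)F)C(F)(F)F
Why: O-sulfonylation of the enol of a cyclic β-keto ester with a hindered amine base, in which the 1,3-dicarbonyl unit can only offer the C1=C2 enol, so the triflate fixes the double bond between C1 and C2 while the cold non-nucleophilic conditions should leave acetonide, silyl ether and C3 untouched.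

Step 6
Reactants: 8 methyl 5-O-(tert-butyldimethylsilyl)-3,4-O-isopropylidene-2-(trifluoromethanesulfonyloxy)shikimate
Product: 9 methyl 5-O-(tert-butyldimethylsilyl)-3,4-O-isopropylideneshikimate
Conditions: Pd(OAc)2 (5 mol%), PPh3 (10 mol%), HCO2H (2 equiv), Et3N (3 equiv), DMF, 60 °C
Reagents that add atoms: none
Why: Palladium-catalysed formate hydrogenolysis of a vinyl triflate, in which zerovalent palladium formed from Pd(OAc)2 and PPh3 inserts into the C2–OTf bond, formate displaces triflate and loses CO2 to give a palladium hydride, and reductive elimination places hydrogen on C2 with the double bond kept between C1 and C2.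

Step 7
Reactants: 9 methyl 5-O-(tert-butyldimethylsilyl)-3,4-O-isopropylideneshikimate
Product: 10 methyl (3R,4S,5R)-3,4-O-isopropylideneshikimate
Conditions: HF·pyridine, pyridine, THF, 0 °C → rt
Reagents that add atoms: none
Why: Fluoride-mediated cleavage of the Si–O bond driven by the strong Si–F bond, with pyridine-buffered HF being neither basic enough to cause elimination across the enoate nor acidic enough to open the acetonide.

Step 8
Reactants: 11 (E)-3-methylpent-2-enoic acid
Product: 12 (E)-3-methylpent-2-enoyl chloride
Conditions: (COCl)2 (1.2 equiv), DMF (cat.), CH2Cl2, 0 °C → rt; concentrated and used directly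
Reagents that add atoms: oxalyl chloride O=C(Cl)C(=O)Cl
Why: Chloroiminium-catalysed (Vilsmeier-type) conversion of the carboxylic acid into its chloride without any base, so the trisubstituted double bond should stay conjugated and E.

Step 9
Reactants: 10 methyl (3R,4S,5R)-3,4-O-isopropylideneshikimate; 12 (E)-3-methylpent-2-enoyl chloride
Product: 13 methyl 3,4-O-isopropylidene-5-O-[(E)-3-methylpent-2-enoyl]shikimate
Conditions: 12 (1.3 equiv), pyridine (3 equiv), DMAP (5 mol%), CH2Cl2, 0 °C
Reagents that add atoms: (E)-3-methylpent-2-enoyl chloride (12) CC/C(C)=C/C(=O)Cl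
Why: Nucleophile-catalysed acylation of the single free hydroxyl (O5) by the acid chloride, with pyridine chosen over a trialkylamine so that no vinylketene forms from the β,β-dialkylacryloyl chloride and the new ester stays conjugated and E; no stereocentre is involved.

Step 10
Reactants: 13 methyl 3,4-O-isopropylidene-5-O-[(E)-3-methylpent-2-enoyl]shikimate
Product: 14 methyl 5-O-[(E)-3-methylpent-2-enoyl]shikimate (free 3,4-diol)
Conditions: TFA/H2O (4:1), 0 °C; evaporation with toluene
Reagents that add atoms: none
Why: Acid-catalysed hydrolysis of the cis-fused dioxolane (acetal cleavage), in which cold aqueous acid should leave the esters and the electron-poor ring alkene alone and, being acidic and not basic, hold back migration of the C5 acyl group to O4.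

Step 11
Reactants: 14 methyl 5-O-[(E)-3-methylpent-2-enoyl]shikimate; 12 (E)-3-methylpent-2-enoyl chloride
Product: 15 methyl (3R,4S,5R)-4-hydroxy-3,5-bis{[(2E)-3-methylpent-2-enoyl]oxy}cyclohex-1-ene-1-carboxylate (target, CNP0268575.1)
Conditions: 12 (1.05 equiv), pyridine (3 equiv), CH2Cl2, −40 → 0 °C
Reagents that add atoms: (E)-3-methylpent-2-enoyl chloride (12) CC/C(C)=C/C(=O)Cl
Why: Kinetically controlled acylation of a diol at low temperature, in which the allylic C3 hydroxyl has only the vinylic CH as its second neighbour whereas the C4 hydroxyl is flanked by two oxygenated carbons and sits next to the electron-withdrawing C5 ester, so the acid chloride should react at O3; no stereocentre is formed or disturbed.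

## Compound list

1 | (R)-4-(tert-butyldimethylsilyloxy)cyclopent-2-en-1-one | O=C1C[C@@H](O[Si](C)(C)C(C)(C)C)C=C1 | starting material
2 | (2S,3R,4R)-4-(tert-butyldimethylsilyloxy)-2,3-dihydroxycyclopentan-1-one | O[C@@H]1C(=O)C[C@@H](O[Si](C)(C)C(C)(C)C)[C@@H]1O | intermediate
3 | (2S,3R,4R)-4-(tert-butyldimethylsilyloxy)-2,3-(isopropylidenedioxy)cyclopentan-1-one | CC1(C)O[C@@H]2C(=O)C[C@@H](O[Si](C)(C)C(C)(C)C)[C@@H]2O1 | intermediate
4 | glycine methyl ester hydrochloride | COC(=O)CN.Cl | starting material
5 | methyl diazoacetate | COC(=O)C=[N+]=[N-] | intermediate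
6 | methyl 5-(tert-butyldimethylsilyloxy)-3,4-(isopropylidenedioxy)-2-oxocyclohexane-1-carboxylate (keto tautomer, C3–C5 as in shikimate, C1 unset) | CC1(C)O[C@@H]2C(=O)C(C(=O)OC)C[C@@H](O[Si](C)(C)C(C)(C)C)[C@@H]2O1 | intermediate (not isolated)
7 | methyl 5-O-(tert-butyldimethylsilyl)-2-hydroxy-3,4-O-isopropylideneshikimate (enol form of the β-keto ester) | CC1(C)O[C@@H]2C(O)=C(C(=O)OC)C[C@@H](O[Si](C)(C)C(C)(C)C)[C@@H]2O1 | intermediate
8 | methyl 5-O-(tert-butyldimethylsilyl)-3,4-O-isopropylidene-2-(trifluoromethanesulfonyloxy)shikimate | CC1(C)O[C@@H]2C(OS(=O)(=O)C(F)(F)F)=C(C(=O)OC)C[C@@H](O[Si](C)(C)C(C)(C)C)[C@@H]2O1 | intermediate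
9 | methyl 5-O-(tert-butyldimethylsilyl)-3,4-O-isopropylideneshikimate | CC1(C)O[C@@H]2C=C(C(=O)OC)C[C@@H](O[Si](C)(C)C(C)(C)C)[C@@H]2O1 | intermediate
10 | methyl (3R,4S,5R)-3,4-O-isopropylideneshikimate | CC1(C)O[C@@H]2C=C(C(=O)OC)C[C@@H](O)[C@@H]2O1 | intermediate
11 | (E)-3-methylpent-2-enoic acid | CC/C(C)=C/C(=O)O | starting material
12 | (E)-3-methylpent-2-enoyl chloride | CC/C(C)=C/C(=O)Cl | intermediate
13 | methyl 3,4-O-isopropylidene-5-O-[(E)-3-methylpent-2-enoyl]shikimate | CC1(C)O[C@@H]2C=C(C(=O)OC)C[C@@H](OC(=O)/C=C(\C)CC)[C@@H]2O1 | intermediate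
14 | methyl 5-O-[(E)-3-methylpent-2-enoyl]shikimate | O[C@@H]1C=C(C(=O)OC)C[C@@H](OC(=O)/C=C(\C)CC)[C@@H]1O | intermediate
15 | methyl (3R,4S,5R)-4-hydroxy-3,5-bis{[(2E)-3-methylpent-2-enoyl]oxy}cyclohex-1-ene-1-carboxylate | CC/C(C)=C/C(=O)O[C@@H]1C=C(C(=O)OC)C[C@@H](OC(=O)/C=C(\C)CC)[C@@H]1O | target

## Step count and risks

Total step count: 11.
Longest linear sequence: 9 steps (1 → 2 → 3 → 7 → 8 → 9 → 10 → 13 → 14 → 15; steps 1, 2, 4, 5, 6, 7, 9, 10, 11). Steps 3 and 8 are one-step side branches that prepare 5 and 12.

Steps most likely to fail:

**Step 4 (ring expansion).** The oxygen-bearing ring carbon may compete in the 1,2-shift, the adduct may collapse to an epoxide instead of rearranging, or the Lewis acid may strip the acetonide or trigger β-elimination of the silyloxy group before insertion. Fallback (sets out from 3, comes back at 7): bond formation and rearrangement are separated and the Lewis acid is dropped. Ketone 3 is treated at −78 °C in THF with the lithium salt of 5, generated with LiN(iPr)2 in the presence of the ketone, to give the tertiary carbinol methyl 2-diazo-2-[4-(tert-butyldimethylsilyloxy)-1-hydroxy-2,3-(isopropylidenedioxy)cyclopentyl]acetate F1. Catalytic Rh2(OAc)4 in CH2Cl2 at room temperature should then expel nitrogen, and the rhodium carbenoid should take up the neighbouring ring CH2 by 1,2-shift to give 7, the electron-poor oxygenated carbon again being the poorer migrating group.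

**Step 11 (selective acylation of O3).** Discrimination between the two hydroxyls may be insufficient, the diol may be over-acylated, or an acyl group may migrate between neighbouring oxygens during reaction or work-up. Fallback (sets out from 9, comes back at 15): O4 alone is protected and O3 and O5 are acylated together, so no acylation has to tell O3 from O4.
- Aqueous TFA removes acetonide and silyl ether of 9 to give methyl shikimate F2.
- TBSCl (2.2 equiv) and imidazole in DMF at 0 °C should silylate the two less hindered hydroxyls to give methyl 3,5-bis-O-(tert-butyldimethylsilyl)shikimate F3; a wrongly silylated isomer can be separated and recycled to F2.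
- 4-Methoxybenzyl trichloroacetimidate with catalytic La(OTf)3 in toluene etherifies the remaining C4 hydroxyl to give methyl 3,5-bis-O-(tert-butyldimethylsilyl)-4-O-(4-methoxybenzyl)shikimate F4.
- HF·pyridine frees O3 and O5 to give methyl 4-O-(4-methoxybenzyl)shikimate F5.
- Acid chloride 12 (2.5 equiv) with pyridine and DMAP gives the diester methyl 4-O-(4-methoxybenzyl)-3,5-di-O-[(E)-3-methylpent-2-enoyl]shikimate F6.
- DDQ in CH2Cl2/pH 7 buffer cleaves the benzyl ether under neutral conditions to give 15.

**Step 5 (enol triflate).** Sulfonylation may occur on carbon instead of oxygen, the base may degrade the polyoxygenated keto ester, or the electron-poor triflate may hydrolyse back to 7 during isolation. Fallback (sets out from 7, comes back at 9, and so also bypasses step 6): the C2 oxygen is removed by reduction and elimination instead of through a triflate. NaBH4 in MeOH at −20 °C reduces the keto tautomer to the β-hydroxy ester methyl 5-(tert-butyldimethylsilyloxy)-2-hydroxy-3,4-(isopropylidenedioxy)cyclohexane-1-carboxylate F7 (mixture at C1 and C2, of no consequence). MsCl and Et3N in CH2Cl2 at 0 °C give the mesylate methyl 5-(tert-butyldimethylsilyloxy)-3,4-(isopropylidenedioxy)-2-(methanesulfonyloxy)cyclohexane-1-carboxylate F8. DBU in CH2Cl2 should then bring about E1cB elimination through the ester enolate at C1, which can only place the double bond between C1 and C2, to give 9.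

## Further compounds

F1 | step 4 | methyl 2-diazo-2-[4-(tert-butyldimethylsilyloxy)-1-hydroxy-2,3-(isopropylidenedioxy)cyclopentyl]acetate (ring stereocentres as in 3, carbinol carbon unset) | CC1(C)O[C@@H]2C(O)(C(=[N+]=[N-])C(=O)OC)C[C@@H](O[Si](C)(C)C(C)(C)C)[C@@H]2O1
F2 | step 11 | methyl shikimate | O[C@@H]1C=C(C(=O)OC)C[C@@H](O)[C@@H]1O
F3 | step 11 | methyl 3,5-bis-O-(tert-butyldimethylsilyl)shikimate | CC(C)(C)[Si](C)(C)O[C@@H]1C=C(C(=O)OC)C[C@@H](O[Si](C)(C)C(C)(C)C)[C@@H]1O
F4 | step 11 | methyl 3,5-bis-O-(tert-butyldimethylsilyl)-4-O-(4-methoxybenzyl)shikimate | CC(C)(C)[Si](C)(C)O[C@@H]1C=C(C(=O)OC)C[C@@H](O[Si](C)(C)C(C)(C)C)[C@@H]1OCc1ccc(OC)cc1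
F5 | step 11 | methyl 4-O-(4-methoxybenzyl)shikimate | O[C@@H]1C=C(C(=O)OC)C[C@@H](O)[C@@H]1OCc1ccc(OC)cc1
F6 | step 11 | methyl 4-O-(4-methoxybenzyl)-3,5-di-O-[(E)-3-methylpent-2-enoyl]shikimate | CC/C(C)=C/C(=O)O[C@@H]1C=C(C(=O)OC)C[C@@H](OC(=O)/C=C(\C)CC)[C@@H]1OCc1ccc(OC)cc1
F7 | step 5 | methyl 5-(tert-butyldimethylsilyloxy)-2-hydroxy-3,4-(isopropylidenedioxy)cyclohexane-1-carboxylate (C1 and C2 unset) | CC1(C)O[C@@H]2C(O)C(C(=O)OC)C[C@@H](O[Si](C)(C)C(C)(C)C)[C@@H]2O1
F8 | step 5 | methyl 5-(tert-butyldimethylsilyloxy)-3,4-(isopropylidenedioxy)-2-(methanesulfonyloxy)cyclohexane-1-carboxylate (C1 and C2 unset) | CC1(C)O[C@@H]2C(OS(C)(=O)=O)C(C(=O)OC)C[C@@H](O[Si](C)(C)C(C)(C)C)[C@@H]2O1
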